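**Assumption:** The target as drawn has no stereocenters, so there is no enantiomer to control. The biaryl axis carries only one ortho OMe on one side and one ortho OH on the other, so it is not configurationally stable. The only stereo-element in the route is the E-chalcone geometry, which is erased on cyclization. Compounds are numbered by first appearance, including the retrosynthesis. Bases, solvents and Pd catalysts are not numbered.

## Retrosynthetic overview
1. Target **1** is disconnected at the C6(flavonol)–C3'(flavone) biaryl bond (Suzuki–Miyaura) into 6-iodoflavonol **2** and flavone pinacol boronate **3**.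
2. **3** comes from bromoflavone **4** (Miyaura borylation). **4** comes from chalcone **5** (I2/DMSO cyclization). **5** comes from acetophenone **6** and aldehyde **7** (Claisen–Schmidt).
3. **2** comes from chalcone **8** (Algar–Flynn–Oyamada). **8** comes from iodoacetophenone **9** and anisaldehyde **10**. **9** comes from resacetophenone **11** (iodination).
4. Both pyranone rings are built inside their own fragments, flavone C-ring first in one branch and flavonol C-ring in the other, and the biaryl bond is made last.
5. The final coupling leaves every OH and OMe in place, so no protecting groups or deprotection are needed.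

## Forward route

**Step 1**
Reactants: **6** 2',6'-dihydroxy-4'-methoxyacetophenone; **7** 3-bromo-4-methoxybenzaldehyde
Product: **5** (E)-3-(3-bromo-4-methoxyphenyl)-1-(2,6-dihydroxy-4-methoxyphenyl)prop-2-en-1-one
Conditions: 50% aq. KOH, EtOH, rt, 48 h; then HCl
Reagents that add atoms: none
Why: Claisen–Schmidt aldol condensation of the phenolate-stabilised acetophenone enolate with a non-enolisable aldehyde gives the thermodynamic E-enone, so the only stereo-element is E-alkene geometry.

**Step 2**
Reactants: **5**
Product: **4** 3'-bromo-5-hydroxy-7,4'-dimethoxyflavone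
Conditions: I2 (0.2 equiv), DMSO, 130 °C, 3 h
Reagents that add atoms: none (I2 is catalytic; DMSO is the terminal oxidant)
Why: Oxa-Michael closure of the 2'-OH onto the enone gives a flavanone, which I2/DMSO oxidises to the flavone (oxidative cyclization). No stereocenter survives. The 5-OH is H-bonded to the carbonyl and the ArBr is untouched.

**Step 3**
Reactants: **4**; **12** bis(pinacolato)diboron
Product: **3** 5-hydroxy-7,4'-dimethoxy-3'-(4,4,5,5-tetramethyl-1,3,2-dioxaborolan-2-yl)flavone
Conditions: B2pin2 (1.3 equiv), Pd(dppf)Cl2 (5 mol%), KOAc, 1,4-dioxane, 90 °C, 12 h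
Reagents that add atoms: B2pin2, CC1(C)OB(OC1(C)C)B1OC(C)(C)C(C)(C)O1
Why: Miyaura borylation converts the aryl bromide to the Bpin ester under mild base. The chromone carbonyl and free 5-OH are tolerated, and no stereocenter is involved.

**Step 4**
Reactants: **11** 2',4'-dihydroxyacetophenone (resacetophenone); **13** N-iodosuccinimide
Product: **9** 2',4'-dihydroxy-5'-iodoacetophenone
Conditions: NIS (1.05 equiv), MeCN, rt, 4 h
Reagents that add atoms: NIS, O=C1CCC(=O)N1I
Why: Electrophilic aromatic iodination goes to C5', which is para to the 2'-OH and ortho to the 4'-OH and is the least hindered activated site. This places iodine ortho to the future 7-OH and at the future C6.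

**Step 5**
Reactants: **9**; **10** 4-methoxybenzaldehyde
Product: **8** (E)-1-(2,4-dihydroxy-5-iodophenyl)-3-(4-methoxyphenyl)prop-2-en-1-one
Conditions: 50% aq. KOH (4 equiv), EtOH, rt, 48 h; then HCl
Reagents that add atoms: none
Why: Claisen–Schmidt condensation; excess base covers the two phenols and the aldehyde cannot enolise, so the E-chalcone forms selectively.

**Step 6**
Reactants: **8**; **14** hydrogen peroxide
Product: **2** 3,7-dihydroxy-6-iodo-4'-methoxyflavone
Conditions: 30% H2O2 (10 equiv), 2 M aq. NaOH, MeOH, 0 °C to rt, 12 h; then HCl
Reagents that add atoms: H2O2, OO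
Why: Algar–Flynn–Oyamada reaction: nucleophilic epoxidation of the enone, then phenoxide opening and oxidation installs the 3-OH and closes the flavonol ring. The aryl iodide is stable to HOO⁻ and no stereocenter remains.

**Step 7**
Reactants: **2**; **3**
Product: **1** target
Conditions: Pd(dppf)Cl2 (10 mol%), K2CO3 (4 equiv), 1,4-dioxane/H2O 4:1, 90 °C, 16 h, N2
Reagents that add atoms: none
Why: Suzuki–Miyaura coupling joins C6 of the iodoflavonol to C3' of the flavone boronate. The extra base equivalents cover the acidic 3-OH and 7-OH, which stay free, so the product is the target with no deprotection.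

**Verification against the target SMILES**
- Flavonol half: 7-OH, 3-OH, 4'-OMe and H-5 (no 5-OH) come from resacetophenone. The 6-aryl group sits ortho to the 7-OH, as the iodine position in **9** dictates.
- Flavone half: 5-OH and 7-OMe come from **6**. The central ring is 4'-OMe with C1' bound to C2 of the flavone and C3' bound to C6 of the flavonol, which matches the SMILES.
- Formula C33H24O10, as the SMILES requires.
- No stereocenters are set or scrambled.

## Compound list
| No. | Name | SMILES | Role |
|---|---|---|---|
| 1 | target | COc1ccc(cc1)-c1oc2cc(O)c(cc2c(=O)c1O)-c1cc(ccc1OC)-c1cc(=O)c2c(O)cc(OC)cc2o1 | target |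
| 2 | 3,7-dihydroxy-6-iodo-4'-methoxyflavone | COc1ccc(cc1)-c1oc2cc(O)c(I)cc2c(=O)c1O | intermediate |
| 3 | 5-hydroxy-7,4'-dimethoxy-3'-Bpin-flavone | COc1ccc(cc1B1OC(C)(C)C(C)(C)O1)-c1cc(=O)c2c(O)cc(OC)cc2o1 | intermediate |
| 4 | 3'-bromo-5-hydroxy-7,4'-dimethoxyflavone | COc1ccc(cc1Br)-c1cc(=O)c2c(O)cc(OC)cc2o1 | intermediate |
| 5 | (E)-3-(3-bromo-4-methoxyphenyl)-1-(2,6-dihydroxy-4-methoxyphenyl)propenone | COc1cc(O)c(C(=O)/C=C/c2ccc(OC)c(Br)c2)c(O)c1 | intermediate |
| 6 | 2',6'-dihydroxy-4'-methoxyacetophenone | CC(=O)c1c(O)cc(OC)cc1O | starting material |
| 7 | 3-bromo-4-methoxybenzaldehyde | COc1ccc(C=O)cc1Br | starting material |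
| 8 | (E)-1-(2,4-dihydroxy-5-iodophenyl)-3-(4-methoxyphenyl)propenone | COc1ccc(/C=C/C(=O)c2cc(I)c(O)cc2O)cc1 | intermediate |
| 9 | 2',4'-dihydroxy-5'-iodoacetophenone | CC(=O)c1cc(I)c(O)cc1O | intermediate |
| 10 | 4-methoxybenzaldehyde | COc1ccc(C=O)cc1 | starting material |
| 11 | 2',4'-dihydroxyacetophenone | CC(=O)c1ccc(O)cc1O | starting material |
| 12 | bis(pinacolato)diboron | CC1(C)OB(OC1(C)C)B1OC(C)(C)C(C)(C)O1 | reagent (starting material) |
| 13 | N-iodosuccinimide | O=C1CCC(=O)N1I | reagent (starting material) |
| 14 | hydrogen peroxide | OO | reagent (starting material) |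

## Summary
**Total steps:** 7. **Longest linear sequence:** 4 steps (1 → 2 → 3 → 7). The iodoflavonol branch (4 → 5 → 6) is 3 steps and runs in parallel.

**Three steps most likely to fail**
1. **Step 7 (Suzuki coupling).** The coupling is sterically hindered (ortho-OH on one partner, ortho-OMe on the other) and uses free phenols and an electron-rich Bpin, so protodeboronation and homocoupling are likely. Fallback: reverse the polarity by making the flavonol-6-Bpin from **2** (Miyaura) and coupling it with bromide **4** directly. Alternatively, build the biaryl first by coupling **9** with 5-formyl-2-methoxyphenylboronic acid and then form the two pyranone rings.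
2. **Step 6 (AFO).** Yields with the free 4'-OH (7-OH) chalcone can be modest, and aurone or over-oxidation by-products can form. Fallback: Auwers route. Condense 6-hydroxycoumaran-3-one (iodinated at C5) with anisaldehyde to the aurone, brominate, and rearrange with KOH to the flavonol.
3. **Step 4 (iodination of 11).** Regioselectivity (C5' versus C3') and di-iodination are concerns. Fallback: Friedel–Crafts acetylation of 4-iodoresorcinol (AcOH, BF3·Et2O), which gives **9** regiospecifically, or buy **9** directly.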